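**Strategy**

The oxolane is disconnected at O1–C5. The key step exploits the fact that ring oxygen O1 and C2 with its ring A can be traced back to an aroyl C=O group, while C5 can be traced back to the unsubstituted ring CH2 of a cyclopropane that already carries the C4 stereocentre. A nucleophile-catalysed Cloke–Wilson rearrangement of an ethyl 1-aroyl-2-benzylcyclopropane-1-carboxylate therefore opens the three-membered ring and closes the 4,5-dihydrofuran in one operation, with C4 carried through. The precursor comes from a glycidol-derived cyclic sulfate and a commercial β-keto ester; hydrogenation, reduction and benzylic equilibration then set C3 and C2.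

Key step: step 4

**Remarks on the chemistry**

- Atom labels O1 and C2–C5 refer to the oxolane of the target: C2 carries ring A, C3 the CH2OH group, C4 the benzyl group with ring B.
- The cyclopropane formed in step 3 is expected as a mixture of epimers at its quaternary carbon. It is drawn as the (1R,2S) epimer, with the aroyl group trans to the benzyl group. Both epimers give the same product in step 4.
- The enantiomeric purity of the target derives from commercial (S)-glycidol.

**Route**

Step 1
Reactants: 1 3,4,5-trimethoxyphenylmagnesium bromide (commercial THF solution); 2 (S)-glycidol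
Product: 3 (2R)-3-(3,4,5-trimethoxyphenyl)propane-1,2-diol
Conditions: 1 (2.5 equiv), CuI (10 mol%), THF, −30 → 0 °C; aq NH4Cl
Reagents that add atoms: none
Why: Copper-catalysed Grignard opening of a terminal epoxide takes place at the unsubstituted carbon once the first equivalent of 1 has deprotonated the hydroxyl group, so the stereocentre of 2 is not touched and changes its descriptor from S to R only because the substituent priorities change.

Step 2
Reactants: 3 (2R)-3-(3,4,5-trimethoxyphenyl)propane-1,2-diol
Product: 5 (4R)-4-(3,4,5-trimethoxybenzyl)-1,3,2-dioxathiolane 2,2-dioxide, via cyclic sulfite 4 (not isolated)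
Conditions: SOCl2, Et3N, CH2Cl2, 0 °C; then RuCl3 (0.5 mol%), NaIO4, MeCN/H2O, 0 °C, 20 min
Reagents that add atoms: thionyl chloride, O=S(Cl)Cl; sodium periodate, [Na+].[O-]I(=O)(=O)=O
Why: Cyclic sulfite formation from a 1,2-diol with SOCl2 followed by RuO4-catalysed oxidation at sulfur (RuCl3 with NaIO4 as terminal oxidant) is the standard one-flask route to 1,2-cyclic sulfates, it breaks no bond at the stereocentre, and the low catalyst loading and short contact time are chosen to spare the electron-rich arene.

Step 3
Reactants: 5 (4R)-4-(3,4,5-trimethoxybenzyl)-1,3,2-dioxathiolane 2,2-dioxide; 6 ethyl 3-oxo-3-(3,4,5-trimethoxyphenyl)propanoate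
Product: 8 ethyl (1R,2S)-1-(3,4,5-trimethoxybenzoyl)-2-(3,4,5-trimethoxybenzyl)cyclopropane-1-carboxylate, via sulfate monoester salt 7 (not isolated)
Conditions: NaH (2.2 equiv), THF, 0 °C → rt, then 60 °C; aq NH4Cl
Reagents that add atoms: none
Why: Cyclopropanation of an active methylene compound by double SN2 alkylation with a 1,2-cyclic sulfate: the sodium enolate of 6 is alkylated at the primary carbon of 5, and the enolate of 7 then closes 3-exo-tet at the secondary sulfate with Walden inversion, which sets the S configuration at the benzyl-bearing ring carbon, while the uncontrolled quaternary centre is erased in step 4.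

Step 4
Reactants: 8 ethyl (1R,2S)-1-(3,4,5-trimethoxybenzoyl)-2-(3,4,5-trimethoxybenzyl)cyclopropane-1-carboxylate
Product: 10 ethyl (4R)-4-(3,4,5-trimethoxybenzyl)-2-(3,4,5-trimethoxyphenyl)-4,5-dihydrofuran-3-carboxylate, via ammonium enolate 9 (not isolated)
Conditions: 1,4-diazabicyclo[2.2.2]octane (DABCO, 0.5 equiv), DMSO, 120 °C, N2
Reagents that add atoms: none
Why: DABCO attacks the unsubstituted CH2 of the doubly acceptor-activated cyclopropane in an SN2 homo-conjugate addition, which cleaves the bond to the quaternary carbon and releases the stabilised keto ester enolate 9; the enolate oxygen of the aryl ketone then displaces the ammonium group at the same carbon and forms the O1–C5 bond. The closest known reaction type is the amine-catalysed Cloke–Wilson ring expansion of 1-acylcyclopropane-1-carboxylates to 4,5-dihydrofuran-3-carboxylates. The one ring is closed by a 5-exo-tet O-alkylation, and because the product is a conjugated vinylogous carbonate this closure is the irreversible exit, whereas C-alkylation of 9 only returns 8. No stereocentre is created: C4 is a spectator that keeps the configuration set in step 3, and the quaternary carbon becomes sp2, so both C1 epimers of 8 converge. The step needs attack at the ring CH2 and not at the benzyl-bearing CH, which is secured by the steric difference between a primary and a secondary ring carbon and by the absence of a donor at the substituted carbon, the arene being insulated by a CH2 group. Amine activation is chosen over Lewis-acid activation for this reason, since an ionising pathway would favour the more substituted carbon and the 5-benzyl regioisomer.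

Step 5
Reactants: 10 ethyl (4R)-4-(3,4,5-trimethoxybenzyl)-2-(3,4,5-trimethoxyphenyl)-4,5-dihydrofuran-3-carboxylate
Product: 11 ethyl (2R,3S,4R)-4-(3,4,5-trimethoxybenzyl)-2-(3,4,5-trimethoxyphenyl)oxolane-3-carboxylate
Conditions: H2 (5 bar), 10% Pd/C, EtOAc, rt
Reagents that add atoms: none
Why: Heterogeneous catalytic hydrogenation delivers both hydrogen atoms syn to the face of the C2=C3 bond opposite the C4 benzyl group, which sets C2 and C3 so that aryl, ester and benzyl groups are all cis, and the neutral aprotic medium keeps hydrogenolysis of the benzylic C2–O1 bond slow.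

Step 6
Reactants: 11 ethyl (2R,3S,4R)-4-(3,4,5-trimethoxybenzyl)-2-(3,4,5-trimethoxyphenyl)oxolane-3-carboxylate
Product: 12 [(2R,3R,4R)-4-(3,4,5-trimethoxybenzyl)-2-(3,4,5-trimethoxyphenyl)oxolan-3-yl]methanol
Conditions: LiAlH4 (1.5 equiv), THF, −10 → 0 °C; H2O, aq NaOH
Reagents that add atoms: none
Why: LiAlH4 reduction of an ester to the primary alcohol is fast at low temperature, so the enolisable C3 centre keeps its configuration and no ring bond is affected.

Step 7
Reactants: 12 [(2R,3R,4R)-4-(3,4,5-trimethoxybenzyl)-2-(3,4,5-trimethoxyphenyl)oxolan-3-yl]methanol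
Product: 13 [(2S,3R,4R)-4-(3,4,5-trimethoxybenzyl)-2-(3,4,5-trimethoxyphenyl)oxolan-3-yl]methanol (target)
Conditions: BF3·OEt2 (0.2 equiv), CH2Cl2, −30 → 0 °C, followed until 12 is consumed; Et3N quench
Reagents that add atoms: none
Why: Lewis-acid-mediated reversible heterolysis of the benzylic C2–O1 bond and re-closure by the C5 oxygen (SN1-type epimerisation of a benzylic ether) equilibrates C2 alone, so the strained all-cis isomer drains into the more stable 2,3-trans isomer with C3 and C4 unchanged, while low temperature, substoichiometric acid and an early quench are meant to hold back the slower Friedel–Crafts capture of the cation by ring B.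

**Compound list**

1 | 3,4,5-trimethoxyphenylmagnesium bromide | COc1cc([Mg]Br)cc(OC)c1OC | starting material
2 | (S)-glycidol, [(2S)-oxiran-2-yl]methanol | OC[C@H]1CO1 | starting material
3 | (2R)-3-(3,4,5-trimethoxyphenyl)propane-1,2-diol | OC[C@H](O)Cc1cc(OC)c(OC)c(OC)c1 | intermediate
4 | (4R)-4-(3,4,5-trimethoxybenzyl)-1,3,2-dioxathiolane 2-oxide (cyclic sulfite, both configurations at sulfur) | O=S1OC[C@@H](Cc2cc(OC)c(OC)c(OC)c2)O1 | intermediate
5 | (4R)-4-(3,4,5-trimethoxybenzyl)-1,3,2-dioxathiolane 2,2-dioxide (cyclic sulfate) | O=S1(=O)OC[C@@H](Cc2cc(OC)c(OC)c(OC)c2)O1 | intermediate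
6 | ethyl 3-oxo-3-(3,4,5-trimethoxyphenyl)propanoate | CCOC(=O)CC(=O)c1cc(OC)c(OC)c(OC)c1 | starting material
7 | sodium (2S)-4-(ethoxycarbonyl)-5-oxo-1,5-bis(3,4,5-trimethoxyphenyl)pentan-2-yl sulfate (C4 epimers, present in the flask as its enolate) | CCOC(=O)C(C[C@@H](Cc1cc(OC)c(OC)c(OC)c1)OS(=O)(=O)[O-])C(=O)c1cc(OC)c(OC)c(OC)c1.[Na+] | intermediate
8 | ethyl (1R,2S)-1-(3,4,5-trimethoxybenzoyl)-2-(3,4,5-trimethoxybenzyl)cyclopropane-1-carboxylate | CCOC(=O)[C@]1(C(=O)c2cc(OC)c(OC)c(OC)c2)C[C@@H]1Cc1cc(OC)c(OC)c(OC)c1 | intermediate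
9 | zwitterionic ammonium enolate: 1-[(2R)-3-(ethoxycarbonyl)-4-oxido-2-(3,4,5-trimethoxybenzyl)-4-(3,4,5-trimethoxyphenyl)but-3-en-1-yl]-4-aza-1-azoniabicyclo[2.2.2]octane | CCOC(=O)C(=C([O-])c1cc(OC)c(OC)c(OC)c1)[C@@H](Cc1cc(OC)c(OC)c(OC)c1)C[N+]12CCN(CC1)CC2 | intermediate
10 | ethyl (4R)-4-(3,4,5-trimethoxybenzyl)-2-(3,4,5-trimethoxyphenyl)-4,5-dihydrofuran-3-carboxylate | CCOC(=O)C1=C(c2cc(OC)c(OC)c(OC)c2)OC[C@@H]1Cc1cc(OC)c(OC)c(OC)c1 | intermediate
11 | ethyl (2R,3S,4R)-4-(3,4,5-trimethoxybenzyl)-2-(3,4,5-trimethoxyphenyl)oxolane-3-carboxylate (all-cis) | COc1cc(C[C@H]2CO[C@@H](c3cc(OC)c(OC)c(OC)c3)[C@H]2C(=O)OCC)cc(OC)c1OC | intermediate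
12 | [(2R,3R,4R)-4-(3,4,5-trimethoxybenzyl)-2-(3,4,5-trimethoxyphenyl)oxolan-3-yl]methanol (all-cis) | COc1cc(C[C@H]2CO[C@@H](c3cc(OC)c(OC)c(OC)c3)[C@H]2CO)cc(OC)c1OC | intermediate
13 | [(2S,3R,4R)-4-(3,4,5-trimethoxybenzyl)-2-(3,4,5-trimethoxyphenyl)oxolan-3-yl]methanol | COc1cc(C[C@H]2CO[C@H](c3cc(OC)c(OC)c(OC)c3)[C@H]2CO)cc(OC)c1OC | target

**Step count**

Total steps: 7
Longest linear sequence: 7 steps (2 → 3 → 5 → 8 → 10 → 11 → 12 → 13)

**Steps most likely to fail**

1. Step 4 (key step). Ring opening by the amine at an unactivated primary cyclopropane carbon may be too slow, so that thermal degradation such as dealkoxycarbonylation of the keto ester in hot DMSO overtakes the rearrangement. Attack at the substituted ring carbon is the less likely deviation. The fallback gives up the ring expansion, sets out from Grignard reagent 1 and comes back to the route at target 13.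
   - (R)-Epichlorohydrin and diethyl malonate (NaOEt, EtOH, reflux) give the bicyclic lactone ethyl (1S,5R)-2-oxo-3-oxabicyclo[3.1.0]hexane-1-carboxylate F1.
   - Copper-catalysed homo-conjugate addition of 1 (CuI, THF, −30 °C) opens its cyclopropane CH2 and gives the trans lactone ester ethyl (3S,4R)-2-oxo-4-(3,4,5-trimethoxybenzyl)oxolane-3-carboxylate F2.
   - Krapcho dealkoxycarbonylation (LiCl, wet DMSO, 140 °C) gives (4R)-4-(3,4,5-trimethoxybenzyl)oxolan-2-one F3.
   - Its lithium enolate (LDA, THF, −78 °C) adds to 3,4,5-trimethoxybenzaldehyde anti to the benzyl group and gives the hydroxy lactone (3S,4R)-3-[hydroxy(3,4,5-trimethoxyphenyl)methyl]-4-(3,4,5-trimethoxybenzyl)oxolan-2-one F4, as carbinol epimers that are both usable.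
   - LiAlH4 (THF, 0 °C) gives the triol (2R,3R)-2-[hydroxy(3,4,5-trimethoxyphenyl)methyl]-3-(3,4,5-trimethoxybenzyl)butane-1,4-diol F5.
   - BF3·OEt2 (CH2Cl2, −30 °C) ionises the benzylic alcohol; the hydroxyl of the CH2OH next to the benzyl-bearing carbon closes the oxolane trans to the neighbouring CH2OH group, which gives 13.

2. Step 7. Irreversible intramolecular Friedel–Crafts capture of the C2 cation by the electron-rich ring B may compete with re-closure of the oxolane during the repeated ionisations that equilibration needs. Incomplete epimerisation is the other deviation. The fallback fixes C2 in a single ring-closing event instead of equilibrating a preformed ring; it sets out from dihydrofuran 10 and comes back at 13.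
   - Aqueous acid (2 M HCl, THF, 50 °C) hydrolyses the enol ether, and the γ-hydroxy β-keto ester lactonises with loss of ethanol to the keto lactone (3S,4R)-3-(3,4,5-trimethoxybenzoyl)-4-(3,4,5-trimethoxybenzyl)oxolan-2-one F6. Its acidic C3 settles trans to the benzyl group.
   - NaBH4 (MeOH, 0 °C) reduces the ketone to hydroxy lactone F4.
   - LiAlH4 gives triol F5, and the cyclodehydration described under the first fallback gives 13.

3. Step 3. O-alkylation of the ambident keto ester enolate by the hard sulfate electrophile in the intermolecular stage may divert material into enol ethers. A 5-exo closure through oxygen in the second stage is the less likely deviation. The fallback uses a carbanion that alkylates only at carbon and adds the aryl ketone afterwards; it sets out from cyclic sulfate 5 and comes back at 8.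
   - Ethyl 3-chloro-3-oxopropanoate and N,O-dimethylhydroxylamine hydrochloride (Et3N, CH2Cl2, 0 °C) give the amide ester ethyl 3-[methoxy(methyl)amino]-3-oxopropanoate F7.
   - Its sodium enolate (NaH, THF, then 60 °C) is alkylated twice by 5 as in step 3 and gives ethyl (2S)-1-[methoxy(methyl)carbamoyl]-2-(3,4,5-trimethoxybenzyl)cyclopropane-1-carboxylate F8, as C1 epimers.
   - Addition of 1 (THF, −20 °C) to the N-methoxy-N-methylamide (Weinreb ketone synthesis through a chelated tetrahedral intermediate) installs the aroyl group and gives 8.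

Further compounds
F1 | step 4 | ethyl (1S,5R)-2-oxo-3-oxabicyclo[3.1.0]hexane-1-carboxylate | CCOC(=O)[C@]12C[C@H]1COC2=O
F2 | step 4 | ethyl (3S,4R)-2-oxo-4-(3,4,5-trimethoxybenzyl)oxolane-3-carboxylate | O=C1OC[C@H](Cc2cc(OC)c(OC)c(OC)c2)[C@H]1C(=O)OCC
F3 | step 4 | (4R)-4-(3,4,5-trimethoxybenzyl)oxolan-2-one | O=C1OC[C@H](Cc2cc(OC)c(OC)c(OC)c2)C1
F4 | step 4 | (3S,4R)-3-[hydroxy(3,4,5-trimethoxyphenyl)methyl]-4-(3,4,5-trimethoxybenzyl)oxolan-2-one (carbinol epimers) | O=C1OC[C@H](Cc2cc(OC)c(OC)c(OC)c2)[C@H]1C(O)c1cc(OC)c(OC)c(OC)c1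
F5 | step 4 | (2R,3R)-2-[hydroxy(3,4,5-trimethoxyphenyl)methyl]-3-(3,4,5-trimethoxybenzyl)butane-1,4-diol (carbinol epimers) | OC[C@H](Cc1cc(OC)c(OC)c(OC)c1)[C@H](CO)C(O)c1cc(OC)c(OC)c(OC)c1
F6 | step 7 | (3S,4R)-3-(3,4,5-trimethoxybenzoyl)-4-(3,4,5-trimethoxybenzyl)oxolan-2-one | O=C1OC[C@H](Cc2cc(OC)c(OC)c(OC)c2)[C@H]1C(=O)c1cc(OC)c(OC)c(OC)c1
F7 | step 3 | ethyl 3-[methoxy(methyl)amino]-3-oxopropanoate | CCOC(=O)CC(=O)N(C)OC
F8 | step 3 | ethyl (2S)-1-[methoxy(methyl)carbamoyl]-2-(3,4,5-trimethoxybenzyl)cyclopropane-1-carboxylate (C1 epimers) | CCOC(=O)C1(C(=O)N(C)OC)C[C@@H]1Cc1cc(OC)c(OC)c(OC)c1
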